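The target forms when electrophile and nucleophile react beside a solid base, and the question is how much electrophile has reacted at the end.

in all of them: electrophile 0.50 M

| charge | nucleophile | solid base | remark | time |
|---|---|---|---|---|
| teal | 0.75 equiv | 1.1 equiv | run made earlier |  |
| violet | 1.5 equiv | 1.1 equiv | run made earlier |  |
| grey | 1.9 equiv | 1.1 equiv | run made earlier |  |
| elm | 1.00 equiv | 1.10 equiv |  | 4.0 d |
| ash | 2.00 equiv | 1.10 equiv |  | 4.0 d |

| run | time / d | electrophile / % | target / % |
|---|---|---|---|
| teal | 0.833 | 70.4 | 27.2 |
| teal | 1.67 | 67.6 | 29.7 |
| teal | 2.50 | 64.2 | 31.5 |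
| teal | 3.00 | 63.9 | 32.2 |
| teal | 4.00 | 62.4 | 32.8 |
| violet | 0.333 | 56.1 | 39.1 |
| violet | 1.04 | 41.3 | 51.0 |
| violet | 1.67 | 37.9 | 55.2 |
| violet | 3.00 | 33.7 | 58.4 |
| violet | 4.00 | 30.4 | 60.7 |
| grey | 0.333 | 47.4 | 46.8 |
| grey | 0.625 | 36.8 | 56.2 |
| grey | 1.04 | 30.5 | 61.0 |
| grey | 2.00 | 24.1 | 66.8 |
| grey | 4.00 | 18.1 | 72.2 |

(scatter of a reading: 0.5 percentage points)

- solid base is a solid; its amount is given per volume of the solution
- at the start none of the solid base is in solution

* part of the electrophile that has reacted at the end, elm
* part of the electrophile that has reacted at the end, ash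
* what raising the equivalents of nucleophile from its lowest to its highest value here does to the part of the electrophile that has reacted (changes below 5 percentage points count as none) (no change / it falls / it rises)

**What do the runs show first?** Teal is crawling: between 2.50 d and 4.00 d its electrophile moves from 64.2% to 62.4%, so the run is stalling with electrophile still present.

**What does that stall measure?** Teal gives 1.99 for n, the toll: equivalents of nucleophile spent per equivalent of electrophile reacted. This is a reading, so it carries the scatter of the readings. It makes nucleophile the likely limiting reagent at low charge.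

**How do you use n?** The stall line S is the nucleophile charge divided by n, capped at complete conversion. For elm, S is 50.1%. For ash, it is 100%.

**But do flasks reach S by the end?** Not quite. By 4.0 d, violet stands at 92.6% of its S and grey at 86.0%, so grey falls further short. My own reckoning therefore puts elm between 46.4% and 50.1%, and ash near 86.0%, with conversion rising with nucleophile.

**And the forecast?** It gives 48.5% for elm, inside my range, and 84.5% for ash, below my figure; its answer on the trend is: it rises. Its ground is that teal's stall suggests “about two nucleophiles are consumed per electrophile reacted, or that an equivalent loss occurs”.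

The flask gives 49.1% for elm and 86.0% for ash; its answer on the trend is: it rises, by 37 percentage points.

    electrophile + nucleophile → acid set free + target (k = 0.177 M⁻¹ h⁻¹)
    nucleophile + acid set free ⇌ protonated nucleophile, settled at all times (K = 2900 M⁻¹)
    acid set free + free base ⇌ salt of the base, settled at all times (K = 21.8 M⁻¹)
    nucleophile ⇌ dormant form (K = 1.75, k = 0.0361 h⁻¹)
    solid base ⇌ free base, rate k5*(cs5 - [free base]) while solid is left; crystals form when [free base] > cs5 (solubility = 0.0910 M, k = 0.110 h⁻¹)
    target ⇌ isomer of the product (K = 0.151, k = 0.0399 h⁻¹)

Elm ends 1.0 point under S, with free nucleophile at 1.5% of its charge against 51% of the electrophile, and with protonated nucleophile at 0.216 M. Elm does not stay there: it reaches 64.5% by 40.0 d. A neighbour of ash charged with 0.500 equiv of nucleophile has S at 25.1%. At 4.00 d, with free nucleophile at 1.3% of its charge, that neighbour stands a little over its S, having reacted 26.4% of its electrophile.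

The earlier runs and the new flask are simulated for an exercise.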